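## Retrosynthetic overview

1. Last C–O events: the ring A carbinol is acylated with (3R,5S)-3-hydroxy-3,5-dimethylheptanoic acid, then the lactone α-ketone is reduced. Ring D is closed by an aerobic copper-catalysed oxidative lactonisation of a terminal alkynol, which forms the lactone C–O bond and the α-carbonyl together (new reaction).
2. Ring C: ring-closing metathesis (isopropenyl + allyl) on a silylene-tied 1,3-diol.
3. Union: chelation-controlled addition of a Shapiro-derived 2-lithioalkene (rings A/B) to a β-hydroxy ynone made from ethyl (S)-3-hydroxybutanoate (Fráter–Seebach).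
4. Rings A and B in one step: Pauson–Khand reaction of an Evans-derived 1,7-enyne, then CBS reduction and hydroxyl-directed hydrogenation.
5. Ring order: A+B, then C, then D. Side-chain acid: carbocupration, Sharpless epoxidation, hydride opening, oxidation.

Assumption: rings are lettered A (cyclopentane), B (cyclohexane), C (cyclooctene) and D (δ-lactone); all numbered starting materials are taken as catalogue chemicals.

## Route

Step 1
Reactants: 1 3-methylbut-1-yne
Product: 3 4-methylpent-2-yn-1-ol, via lithium acetylide 2 (not isolated)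
Conditions: n-BuLi, THF, −78 °C; then (CH2O)n, −78 → 23 °C; H2O
Reagents that add atoms: paraformaldehyde (formaldehyde unit), C=O
Why: 1,2-Addition of a lithium acetylide to formaldehyde is the standard route to primary propargylic alcohols and creates no stereocentre.

Step 2
Reactants: 3 4-methylpent-2-yn-1-ol
Product: 4 1-bromo-4-methylpent-2-yne
Conditions: CBr4, PPh3, CH2Cl2, 0 °C
Reagents that add atoms: carbon tetrabromide, BrC(Br)(Br)Br
Why: Appel bromination converts the primary propargylic alcohol into the bromide under neutral conditions without allenyl rearrangement.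

Step 3
Reactants: 5 (S)-4-benzyl-1,3-oxazolidin-2-one; 6 ethyl (E)-4-chloro-4-oxobut-2-enoate
Product: 7 ethyl (E)-4-[(S)-4-benzyl-2-oxo-1,3-oxazolidin-3-yl]-4-oxobut-2-enoate
Conditions: LiCl, Et3N, THF, 0 → 23 °C
Reagents that add atoms: none
Why: Mild N-acylation of the Evans auxiliary by the acid chloride keeps the E double bond intact and creates no new stereocentre.

Step 4
Reactants: 7 ethyl (E)-4-[(S)-4-benzyl-2-oxo-1,3-oxazolidin-3-yl]-4-oxobut-2-enoate; 8 trimethyl(2-methylprop-2-en-1-yl)silane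
Product: 9 ethyl (S)-2-{2-[(S)-4-benzyl-2-oxo-1,3-oxazolidin-3-yl]-2-oxoethyl}-4-methylpent-4-enoate
Conditions: TiCl4, CH2Cl2, −78 °C; then H2O
Reagents that add atoms: none
Why: Hosomi–Sakurai conjugate allylation of the TiCl4-chelated s-cis imide delivers the methallyl group to the carbon β to the imide (the ester-bearing carbon) from the face opposite the benzyl group, setting that centre (S).

Step 5
Reactants: 9 ethyl (S)-2-{2-[(S)-4-benzyl-2-oxo-1,3-oxazolidin-3-yl]-2-oxoethyl}-4-methylpent-4-enoate; 4 1-bromo-4-methylpent-2-yne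
Product: 11 ethyl (2S,3S)-3-{[(S)-4-benzyl-2-oxo-1,3-oxazolidin-3-yl]carbonyl}-7-methyl-2-(2-methylprop-2-en-1-yl)oct-5-ynoate, via sodium enolate 10 (not isolated)
Conditions: NaN(SiMe3)2, THF, −78 °C; then 4, −78 → −40 °C
Reagents that add atoms: none
Why: Evans alkylation of the chelated Z-enolate by the propargylic bromide occurs anti to the benzyl group, setting the second centre (S) and so the syn (threo) dialkyl succinate pattern that becomes the trans ring B substituents.

Step 6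
Reactants: 11 ethyl (2S,3S)-3-{[(S)-4-benzyl-2-oxo-1,3-oxazolidin-3-yl]carbonyl}-7-methyl-2-(2-methylprop-2-en-1-yl)oct-5-ynoate
Product: 12 ethyl (5S,6S,7aS)-5-{[(S)-4-benzyl-2-oxo-1,3-oxazolidin-3-yl]carbonyl}-7a-methyl-2-oxo-3-(propan-2-yl)-2,4,5,6,7,7a-hexahydro-1H-indene-6-carboxylate
Conditions: Co2(CO)8 (20 mol %), tetramethylthiourea (1.2 equiv), CO (1 atm), benzene, 70 °C
Reagents that add atoms: carbon monoxide, [C-]#[O+]
Why: The intramolecular Pauson–Khand [2+2+1] cyclisation of the 1,7-enyne builds rings A and B together, and a chair-like transition state with both tether substituents equatorial puts the new quaternary methyl trans to the ester-bearing carbon (7aS).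

Step 7
Reactants: 12 ethyl (5S,6S,7aS)-5-{[(S)-4-benzyl-2-oxo-1,3-oxazolidin-3-yl]carbonyl}-7a-methyl-2-oxo-3-(propan-2-yl)-2,4,5,6,7,7a-hexahydro-1H-indene-6-carboxylate
Product: 13 ethyl (2R,5S,6S,7aS)-5-{[(S)-4-benzyl-2-oxo-1,3-oxazolidin-3-yl]carbonyl}-2-hydroxy-7a-methyl-3-(propan-2-yl)-2,4,5,6,7,7a-hexahydro-1H-indene-6-carboxylate
Conditions: (S)-2-methyl-CBS-oxazaborolidine (0.3 equiv), catecholborane, toluene, −78 °C
Reagents that add atoms: none
Why: Corey–Bakshi–Shibata reduction of the 2-substituted cyclopentenone is catalyst-controlled (the alkene side acts as the large group) and gives the (2R)-allylic alcohol with the hydroxyl on the face anti to the angular methyl.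

Step 8
Reactants: 13 ethyl (2R,5S,6S,7aS)-5-{[(S)-4-benzyl-2-oxo-1,3-oxazolidin-3-yl]carbonyl}-2-hydroxy-7a-methyl-3-(propan-2-yl)-2,4,5,6,7,7a-hexahydro-1H-indene-6-carboxylate
Product: 14 ethyl (2R,3R,3aS,5S,6S,7aS)-5-{[(S)-4-benzyl-2-oxo-1,3-oxazolidin-3-yl]carbonyl}-2-hydroxy-7a-methyl-3-(propan-2-yl)octahydro-1H-indene-6-carboxylate
Conditions: [Ir(cod)(PCy3)(py)]PF6 (10 mol %), H2 (30 bar), CH2Cl2, 23 °C
Reagents that add atoms: none
Why: Hydroxyl-directed hydrogenation of the tetrasubstituted alkene adds both hydrogens syn to the carbinol oxygen, setting the trans ring fusion (3aS) and the isopropyl-bearing carbon (3R, isopropyl cis to the angular methyl).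

Step 9
Reactants: 14 ethyl (2R,3R,3aS,5S,6S,7aS)-5-{[(S)-4-benzyl-2-oxo-1,3-oxazolidin-3-yl]carbonyl}-2-hydroxy-7a-methyl-3-(propan-2-yl)octahydro-1H-indene-6-carboxylate
Product: 15 tert-butyldimethylsilyl ether of 14
Conditions: t-BuMe2SiOTf, 2,6-lutidine, CH2Cl2, 0 °C
Reagents that add atoms: tert-butyldimethylsilyl trifluoromethanesulfonate, CC(C)(C)[Si](C)(C)OS(=O)(=O)C(F)(F)F
Why: Silylation of the secondary alcohol with the silyl triflate protects it for the organolithium steps that follow.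

Step 10
Reactants: 15 tert-butyldimethylsilyl ether of 14
Product: 16 (2R,3R,3aS,5S,6S,7aS)-2-[(tert-butyldimethylsilyl)oxy]-6-(ethoxycarbonyl)-7a-methyl-3-(propan-2-yl)octahydro-1H-indene-5-carboxylic acid
Conditions: LiOH, H2O2, THF/H2O, 0 °C; then Na2SO3; then HCl (pH 3)
Reagents that add atoms: hydrogen peroxide (as LiOOH), OO
Why: Hydroperoxide cleavage of the N-acyl oxazolidinone is selective for the exocyclic acyl group, leaves the ethyl ester untouched and releases the auxiliary.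

Step 11
Reactants: 16 (2R,3R,3aS,5S,6S,7aS)-2-[(tert-butyldimethylsilyl)oxy]-6-(ethoxycarbonyl)-7a-methyl-3-(propan-2-yl)octahydro-1H-indene-5-carboxylic acid
Product: 18 (2R,3R,3aS,5S,6S,7aS)-6-acetyl-2-[(tert-butyldimethylsilyl)oxy]-7a-methyl-3-(propan-2-yl)octahydro-1H-indene-5-carboxylic acid, via α-silyl ketone 17 (not isolated)
Conditions: Me3SiCH2Li (3.5 equiv), THF, −78 → 0 °C; then MeOH, 23 °C; then HCl (aq, pH 3)
Reagents that add atoms: (trimethylsilyl)methyllithium, C[Si](C)(C)C[Li]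
Why: One-pot ester-to-methyl-ketone conversion by acyl substitution, in which the lithium carboxylate is inert, the addition stops at the enolised α-silyl ketone and methanolysis (protodesilylation) unveils the acetyl group in its thermodynamic equatorial position.

Step 12
Reactants: 18 (2R,3R,3aS,5S,6S,7aS)-6-acetyl-2-[(tert-butyldimethylsilyl)oxy]-7a-methyl-3-(propan-2-yl)octahydro-1H-indene-5-carboxylic acid
Product: 19 (2R,3R,3aS,5S,6S,7aS)-2-[(tert-butyldimethylsilyl)oxy]-7a-methyl-3-(propan-2-yl)-6-(prop-1-en-2-yl)octahydro-1H-indene-5-carboxylic acid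
Conditions: Ph3PCH3Br, KOt-Bu (3 equiv each), THF, 0 → 60 °C; then HCl (aq, pH 3)
Reagents that add atoms: methyltriphenylphosphonium bromide, C[P+](c1ccccc1)(c1ccccc1)c1ccccc1.[Br-]
Why: Wittig methylenation of the methyl ketone gives the isopropenyl group while the potassium carboxylate stays inert.

Step 13
Reactants: 19 (2R,3R,3aS,5S,6S,7aS)-2-[(tert-butyldimethylsilyl)oxy]-7a-methyl-3-(propan-2-yl)-6-(prop-1-en-2-yl)octahydro-1H-indene-5-carboxylic acid
Product: 20 1-[(2R,3R,3aS,5S,6S,7aS)-2-[(tert-butyldimethylsilyl)oxy]-7a-methyl-3-(propan-2-yl)-6-(prop-1-en-2-yl)octahydro-1H-inden-5-yl]ethan-1-one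
Conditions: MeLi (3 equiv), Et2O, 0 °C; then HCl (aq), 0 °C
Reagents that add atoms: methyllithium, C[Li]
Why: Addition of methyllithium to the lithium carboxylate stops at the dilithium gem-diolate, which gives the methyl ketone on work-up (acid-to-methyl-ketone synthesis) with the acetyl group equatorial.

Step 14
Reactants: 20 1-[(2R,3R,3aS,5S,6S,7aS)-2-[(tert-butyldimethylsilyl)oxy]-7a-methyl-3-(propan-2-yl)-6-(prop-1-en-2-yl)octahydro-1H-inden-5-yl]ethan-1-one
Product: 21 2,4,6-tri(propan-2-yl)benzenesulfonylhydrazone of ketone 20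
Conditions: 2,4,6-(i-Pr)3C6H2SO2NHNH2, THF, 23 °C
Reagents that add atoms: 2,4,6-tri(propan-2-yl)benzenesulfonohydrazide, CC(C)c1cc(C(C)C)c(S(=O)(=O)NN)c(C(C)C)c1
Why: Condensation gives the trisylhydrazone needed for a Shapiro reaction directed to the methyl group.

Step 15
Reactants: 22 ethyl (S)-3-hydroxybutanoate; 23 3-bromoprop-1-ene
Product: 25 ethyl (2S,3S)-3-hydroxy-2-(prop-2-en-1-yl)butanoate, via dilithium alkoxide-enolate 24 (not isolated)
Conditions: LiN(i-Pr)2 (2.2 equiv), THF, −78 → −20 °C; then 23, DMPU, −78 → −10 °C; H2O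
Reagents that add atoms: none
Why: In the Fráter–Seebach alkylation the chelated dianion is allylated anti to the methyl group of the carbinol carbon, giving the anti (2S,3S) product.

Step 16
Reactants: 25 ethyl (2S,3S)-3-hydroxy-2-(prop-2-en-1-yl)butanoate
Product: 26 (2S,3S)-3-hydroxy-N-methoxy-N-methyl-2-(prop-2-en-1-yl)butanamide
Conditions: MeNH(OMe)·HCl, i-PrMgCl, THF, −20 → 0 °C
Reagents that add atoms: N,O-dimethylhydroxylamine hydrochloride, CNOC.Cl
Why: Aminolysis of the ester by the magnesium amide gives the Weinreb amide directly, without hydroxyl protection and without epimerising the α-centre.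

Step 17
Reactants: 26 (2S,3S)-3-hydroxy-N-methoxy-N-methyl-2-(prop-2-en-1-yl)butanamide; 27 ethynyltri(propan-2-yl)silane
Product: 29 (4S,5S)-5-hydroxy-4-(prop-2-en-1-yl)-1-[tri(propan-2-yl)silyl]hex-1-yn-3-one, via lithium silylacetylide 28 (not isolated)
Conditions: 27 (2.3 equiv), n-BuLi, THF, −78 °C; then 26, −78 → 0 °C; NH4Cl (aq)
Reagents that add atoms: none
Why: In the Weinreb ketone synthesis the chelated tetrahedral intermediate blocks over-addition and releases the ynone on work-up.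

Step 18
Reactants: 21 2,4,6-tri(propan-2-yl)benzenesulfonylhydrazone of ketone 20; 29 (4S,5S)-5-hydroxy-4-(prop-2-en-1-yl)-1-[tri(propan-2-yl)silyl]hex-1-yn-3-one
Product: 32 di-tert-butylsilylene acetal of the union diol, via vinyllithium 30 (not isolated), via dilithium dialkoxide 31 (not isolated)
Conditions: 21, n-BuLi (2.1 equiv), THF, −78 → 0 °C; add to 29 pre-treated with LiN(SiMe3)2 (1.0 equiv) and MgBr2·OEt2, THF, −78 °C; then t-Bu2Si(OTf)2 (2.5 equiv), −78 → 0 °C
Reagents that add atoms: di-tert-butylsilyl bis(trifluoromethanesulfonate), CC(C)(C)[Si](OS(=O)(=O)C(F)(F)F)(OS(=O)(=O)C(F)(F)F)C(C)(C)C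
Why: A Shapiro reaction gives the 2-lithioalkene, whose chelation-controlled (Cram–Reetz, β-alkoxide chelate) 1,2-addition to the ynone anti to the allyl group sets the tertiary carbinol as in the target, and the 1,3-dialkoxide is trapped as a cyclic silylene.

Step 19
Reactants: 32 di-tert-butylsilylene acetal of the union diol
Product: 33 rings A–C tricycle with silylene acetal and silylethynyl group
Conditions: second-generation Grubbs catalyst (15 mol %), toluene (1 mM), 80 °C
Reagents that add atoms: none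
Why: Ring-closing metathesis of the isopropenyl and allyl groups closes ring C with the Z trisubstituted alkene enforced by the eight-membered ring, while the exocyclic methylene (flanked by a quaternary and a tertiary carbon, its five-membered closure trans-fused to the dioxasilinane) and the bulky silylalkyne should stay out.

Step 20
Reactants: 33 rings A–C tricycle with silylene acetal and silylethynyl group
Product: 34 rings A–C triol with terminal alkyne
Conditions: Bu4NF (6 equiv), THF, 0 → 23 °C; H2O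
Reagents that add atoms: none
Why: Fluoride-mediated desilylation removes the silylene acetal, the silyl ether and the alkynyl silane in one operation.

Step 21
Reactants: 34 rings A–C triol with terminal alkyne
Product: 35 rings A–D α-keto lactone with free ring A hydroxyl
Conditions: CuBr (10 mol %), 2-picolinic acid (20 mol %), O2 (1 atm), MeCN (5 mM), blue LEDs, 25 °C
Reagents that add atoms: dioxygen, O=O
Why: Proposed new method: an intramolecular aerobic copper-catalysed oxidative lactonisation–diketonisation of an aliphatic terminal alkynol, in which the copper acetylide is oxygenated by O2 to an α-oxoacyl (glyoxal-level) copper species that is captured 6-exo by the secondary hydroxyl and oxidised at the lactol stage, so that the lactone C–O bond and the α-carbonyl of ring D form in one step (ring geometry forbids a cyclic ynol ether, so oxygenation must precede C–O formation, and high dilution suppresses Glaser coupling); the closest known reaction type is the intermolecular copper/O2 oxidative coupling of aryl alkynes with amines or alcohols to α-ketoamides and α-ketoesters.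

Step 22
Reactants: 36 (S)-1-bromo-2-methylbutane; 37 ethyl but-2-ynoate
Product: 39 ethyl (2E,5S)-3,5-dimethylhept-2-enoate, via Grignard reagent 38 (not isolated)
Conditions: 36, Mg, THF, 40 °C; then CuI (10 mol %), 37, THF, −78 °C; H2O at −78 °C
Reagents that add atoms: none
Why: Copper-catalysed syn-carbometalation of the ynoate and low-temperature protonation place the new alkyl group trans to the ester (E), and the remote stereocentre comes unchanged from the chiral bromide.

Step 23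
Reactants: 39 ethyl (2E,5S)-3,5-dimethylhept-2-enoate
Product: 40 (2E,5S)-3,5-dimethylhept-2-en-1-ol
Conditions: i-Bu2AlH (2.2 equiv), CH2Cl2, −78 °C
Reagents that add atoms: none
Why: 1,2-Reduction of the enoate by the aluminium hydride gives the allylic alcohol without touching the alkene geometry.

Step 24
Reactants: 40 (2E,5S)-3,5-dimethylhept-2-en-1-ol
Product: 41 {(2R,3R)-3-methyl-3-[(2S)-2-methylbutyl]oxiran-2-yl}methanol
Conditions: Ti(Oi-Pr)4 (10 mol %), (−)-diethyl D-tartrate (12 mol %), t-BuOOH, 4 Å sieves, CH2Cl2, −20 °C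
Reagents that add atoms: tert-butyl hydroperoxide, CC(C)(C)OO
Why: Sharpless asymmetric epoxidation of the trisubstituted E-allylic alcohol is reagent-controlled and sets the quaternary C–O centre (2R,3R, as for geraniol with the D-tartrate).

Step 25
Reactants: 41 {(2R,3R)-3-methyl-3-[(2S)-2-methylbutyl]oxiran-2-yl}methanol
Product: 42 (3R,5S)-3,5-dimethylheptane-1,3-diol
Conditions: NaAlH2(OCH2CH2OMe)2, THF, 0 °C
Reagents that add atoms: none
Why: Hydroxyl-directed hydride opening of the 2,3-epoxy alcohol at C-2 gives the 1,3-diol and leaves the tertiary C–O bond (3R) untouched.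

Step 26
Reactants: 42 (3R,5S)-3,5-dimethylheptane-1,3-diol
Product: 43 (3R,5S)-3-hydroxy-3,5-dimethylheptanoic acid
Conditions: TEMPO (10 mol %), NaOCl (5 mol %), NaClO2, MeCN/phosphate buffer (pH 6.7), 35 °C
Reagents that add atoms: sodium chlorite, [Na+].[O-]Cl=O
Why: Nitroxyl-catalysed oxidation with chlorite as terminal oxidant converts only the primary alcohol into the acid and cannot oxidise the tertiary alcohol.

Step 27
Reactants: 35 rings A–D α-keto lactone with free ring A hydroxyl; 43 (3R,5S)-3-hydroxy-3,5-dimethylheptanoic acid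
Product: 44 α-keto lactone acylated on the ring A hydroxyl by acid 43
Conditions: 2-methyl-6-nitrobenzoic anhydride, DMAP, Et3N, CH2Cl2, 0 → 23 °C
Reagents that add atoms: none
Why: Shiina esterification acylates the only secondary hydroxyl (the two other hydroxyls are tertiary) with retention at the carbinol carbon.

Step 28
Reactants: 44 α-keto lactone acylated on the ring A hydroxyl by acid 43
Product: 45 CNP0331120.1
Conditions: NaBH4 (0.5 equiv), MeOH/THF, −40 °C
Reagents that add atoms: none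
Why: Chemoselective borohydride reduction of the activated α-keto lactone ketone, with hydride attacking anti to the axial ring C bond on the neighbouring carbinol carbon, gives the equatorial secondary alcohol trans to the tertiary hydroxyl (S).

## Compound list

1 | 3-methylbut-1-yne | CC(C)C#C | starting material
2 | lithium 3-methylbut-1-yn-1-ide | CC(C)C#C[Li] | intermediate
3 | 4-methylpent-2-yn-1-ol | CC(C)C#CCO | intermediate
4 | 1-bromo-4-methylpent-2-yne | CC(C)C#CCBr | intermediate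
5 | (S)-4-benzyl-1,3-oxazolidin-2-one | O=C1OC[C@H](Cc2ccccc2)N1 | starting material
6 | ethyl (E)-4-chloro-4-oxobut-2-enoate | CCOC(=O)/C=C/C(Cl)=O | starting material
7 | ethyl (E)-4-[(S)-4-benzyl-2-oxo-1,3-oxazolidin-3-yl]-4-oxobut-2-enoate | CCOC(=O)/C=C/C(=O)N1C(=O)OC[C@@H]1Cc1ccccc1 | intermediate
8 | trimethyl(2-methylprop-2-en-1-yl)silane | C=C(C)C[Si](C)(C)C | starting material
9 | ethyl (S)-2-{2-[(S)-4-benzyl-2-oxo-1,3-oxazolidin-3-yl]-2-oxoethyl}-4-methylpent-4-enoate | CCOC(=O)[C@@H](CC(C)=C)CC(=O)N1C(=O)OC[C@@H]1Cc1ccccc1 | intermediate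
10 | sodium (Z)-enolate of imide 9 | CCOC(=O)[C@@H](CC(C)=C)/C=C(\O[Na])N1C(=O)OC[C@@H]1Cc1ccccc1 | intermediate
11 | ethyl (2S,3S)-3-{[(S)-4-benzyl-2-oxo-1,3-oxazolidin-3-yl]carbonyl}-7-methyl-2-(2-methylprop-2-en-1-yl)oct-5-ynoate | CCOC(=O)[C@@H](CC(C)=C)[C@H](CC#CC(C)C)C(=O)N1C(=O)OC[C@@H]1Cc1ccccc1 | intermediate
12 | ethyl (5S,6S,7aS)-5-{[(S)-4-benzyl-2-oxo-1,3-oxazolidin-3-yl]carbonyl}-7a-methyl-2-oxo-3-(propan-2-yl)-2,4,5,6,7,7a-hexahydro-1H-indene-6-carboxylate (rings A and B, enone in ring A) | O=C(N1C(=O)OC[C@@H]1Cc1ccccc1)[C@H]2CC3=C(C(C)C)C(=O)C[C@]3(C)C[C@@H]2C(=O)OCC | intermediate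
13 | ethyl (2R,5S,6S,7aS)-5-{[(S)-4-benzyl-2-oxo-1,3-oxazolidin-3-yl]carbonyl}-2-hydroxy-7a-methyl-3-(propan-2-yl)-2,4,5,6,7,7a-hexahydro-1H-indene-6-carboxylate | O=C(N1C(=O)OC[C@@H]1Cc1ccccc1)[C@H]2CC3=C(C(C)C)[C@H](O)C[C@]3(C)C[C@@H]2C(=O)OCC | intermediate
14 | ethyl (2R,3R,3aS,5S,6S,7aS)-5-{[(S)-4-benzyl-2-oxo-1,3-oxazolidin-3-yl]carbonyl}-2-hydroxy-7a-methyl-3-(propan-2-yl)octahydro-1H-indene-6-carboxylate (trans-fused) | O=C(N1C(=O)OC[C@@H]1Cc1ccccc1)[C@H]2C[C@H]3[C@@H](C(C)C)[C@H](O)C[C@]3(C)C[C@@H]2C(=O)OCC | intermediate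
15 | tert-butyldimethylsilyl ether of 14 | O=C(N1C(=O)OC[C@@H]1Cc1ccccc1)[C@H]2C[C@H]3[C@@H](C(C)C)[C@H](O[Si](C)(C)C(C)(C)C)C[C@]3(C)C[C@@H]2C(=O)OCC | intermediate
16 | (2R,3R,3aS,5S,6S,7aS)-2-[(tert-butyldimethylsilyl)oxy]-6-(ethoxycarbonyl)-7a-methyl-3-(propan-2-yl)octahydro-1H-indene-5-carboxylic acid | OC(=O)[C@H]1C[C@H]2[C@@H](C(C)C)[C@H](O[Si](C)(C)C(C)(C)C)C[C@]2(C)C[C@@H]1C(=O)OCC | intermediate
17 | 6-[(trimethylsilyl)acetyl] analogue of acid 16 (α-silyl ketone in place of the ethyl ester) | OC(=O)[C@H]1C[C@H]2[C@@H](C(C)C)[C@H](O[Si](C)(C)C(C)(C)C)C[C@]2(C)C[C@@H]1C(=O)C[Si](C)(C)C | intermediate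
18 | (2R,3R,3aS,5S,6S,7aS)-6-acetyl-2-[(tert-butyldimethylsilyl)oxy]-7a-methyl-3-(propan-2-yl)octahydro-1H-indene-5-carboxylic acid | OC(=O)[C@H]1C[C@H]2[C@@H](C(C)C)[C@H](O[Si](C)(C)C(C)(C)C)C[C@]2(C)C[C@@H]1C(C)=O | intermediate
19 | (2R,3R,3aS,5S,6S,7aS)-2-[(tert-butyldimethylsilyl)oxy]-7a-methyl-3-(propan-2-yl)-6-(prop-1-en-2-yl)octahydro-1H-indene-5-carboxylic acid | OC(=O)[C@H]1C[C@H]2[C@@H](C(C)C)[C@H](O[Si](C)(C)C(C)(C)C)C[C@]2(C)C[C@@H]1C(C)=C | intermediate
20 | 1-[(2R,3R,3aS,5S,6S,7aS)-2-[(tert-butyldimethylsilyl)oxy]-7a-methyl-3-(propan-2-yl)-6-(prop-1-en-2-yl)octahydro-1H-inden-5-yl]ethan-1-one | CC(=O)[C@H]1C[C@H]2[C@@H](C(C)C)[C@H](O[Si](C)(C)C(C)(C)C)C[C@]2(C)C[C@@H]1C(C)=C | intermediate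
21 | 2,4,6-tri(propan-2-yl)benzenesulfonylhydrazone of ketone 20 | CC(=NNS(=O)(=O)c1c(C(C)C)cc(C(C)C)cc1C(C)C)[C@H]1C[C@H]2[C@@H](C(C)C)[C@H](O[Si](C)(C)C(C)(C)C)C[C@]2(C)C[C@@H]1C(C)=C | intermediate
22 | ethyl (S)-3-hydroxybutanoate | C[C@H](O)CC(=O)OCC | starting material
23 | 3-bromoprop-1-ene | C=CCBr | starting material
24 | dilithium alkoxide-enolate of 22 | C[C@H](O[Li])C=C(O[Li])OCC | intermediate
25 | ethyl (2S,3S)-3-hydroxy-2-(prop-2-en-1-yl)butanoate | C=CC[C@H](C(=O)OCC)[C@H](C)O | intermediate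
26 | (2S,3S)-3-hydroxy-N-methoxy-N-methyl-2-(prop-2-en-1-yl)butanamide | C=CC[C@H](C(=O)N(C)OC)[C@H](C)O | intermediate
27 | ethynyltri(propan-2-yl)silane | C#C[Si](C(C)C)(C(C)C)C(C)C | starting material
28 | lithium [tri(propan-2-yl)silyl]acetylide | [Li]C#C[Si](C(C)C)(C(C)C)C(C)C | intermediate
29 | (4S,5S)-5-hydroxy-4-(prop-2-en-1-yl)-1-[tri(propan-2-yl)silyl]hex-1-yn-3-one | C=CC[C@H](C(=O)C#C[Si](C(C)C)(C(C)C)C(C)C)[C@H](C)O | intermediate
30 | {1-[(2R,3R,3aS,5S,6S,7aS)-2-[(tert-butyldimethylsilyl)oxy]-7a-methyl-3-(propan-2-yl)-6-(prop-1-en-2-yl)octahydro-1H-inden-5-yl]ethenyl}lithium | [Li]C(=C)[C@H]1C[C@H]2[C@@H](C(C)C)[C@H](O[Si](C)(C)C(C)(C)C)C[C@]2(C)C[C@@H]1C(C)=C | intermediate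
31 | dilithium salt of the 1,3-diol formed by addition of 30 to the ketone of 29 (tertiary carbinol configured as in the target) | C=C([C@H]1C[C@H]2[C@@H](C(C)C)[C@H](O[Si](C)(C)C(C)(C)C)C[C@]2(C)C[C@@H]1C(C)=C)[C@](O[Li])(C#C[Si](C(C)C)(C(C)C)C(C)C)[C@@H](CC=C)[C@H](C)O[Li] | intermediate
32 | 2,2-di-tert-butyl-1,3,2-dioxasilinane (silylene acetal) of that diol: 6-methyl, 5-allyl, 4-silylethynyl, 4-[1-(ring A/B-yl)ethenyl] | C=C([C@H]1C[C@H]2[C@@H](C(C)C)[C@H](O[Si](C)(C)C(C)(C)C)C[C@]2(C)C[C@@H]1C(C)=C)[C@](O3)(C#C[Si](C(C)C)(C(C)C)C(C)C)[C@@H](CC=C)[C@H](C)O[Si]3(C(C)(C)C)C(C)(C)C | intermediate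
33 | rings A–C tricycle: cyclooctene closed (Z ring alkene), exocyclic methylene, silylene acetal, silylethynyl group, ring A silyl ether | C=C1[C@H]2C[C@H]3[C@@H](C(C)C)[C@H](O[Si](C)(C)C(C)(C)C)C[C@]3(C)C[C@@H]2/C(C)=C\C[C@H]2[C@H](C)O[Si](C(C)(C)C)(C(C)(C)C)O[C@]12C#C[Si](C(C)C)(C(C)C)C(C)C | intermediate
34 | rings A–C triol with terminal alkyne: ethynyl on the tertiary carbinol of ring C, CH(CH3)OH on the neighbouring ring C carbon, free ring A hydroxyl | C=C1[C@H]2C[C@H]3[C@@H](C(C)C)[C@H](O)C[C@]3(C)C[C@@H]2/C(C)=C\C[C@@H]([C@H](C)O)[C@@]1(O)C#C | intermediate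
35 | rings A–D α-keto lactone: target skeleton with a ketone in place of the lactone secondary alcohol and a free ring A hydroxyl | C=C1[C@H]2C[C@H]3[C@@H](C(C)C)[C@H](O)C[C@]3(C)C[C@@H]2/C(C)=C\C[C@H]2[C@H](C)OC(=O)C(=O)[C@@]12O | intermediate
36 | (S)-1-bromo-2-methylbutane | BrC[C@@H](C)CC | starting material
37 | ethyl but-2-ynoate | CC#CC(=O)OCC | starting material
38 | [(2S)-2-methylbutyl]magnesium bromide | Br[Mg]C[C@@H](C)CC | intermediate
39 | ethyl (2E,5S)-3,5-dimethylhept-2-enoate | CCOC(=O)/C=C(\C)C[C@@H](C)CC | intermediate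
40 | (2E,5S)-3,5-dimethylhept-2-en-1-ol | OC/C=C(\C)C[C@@H](C)CC | intermediate
41 | {(2R,3R)-3-methyl-3-[(2S)-2-methylbutyl]oxiran-2-yl}methanol | OC[C@H]1O[C@]1(C)C[C@@H](C)CC | intermediate
42 | (3R,5S)-3,5-dimethylheptane-1,3-diol | OCC[C@](C)(O)C[C@@H](C)CC | intermediate
43 | (3R,5S)-3-hydroxy-3,5-dimethylheptanoic acid | OC(=O)C[C@](C)(O)C[C@@H](C)CC | intermediate
44 | α-keto lactone 35 acylated on the ring A hydroxyl by acid 43 | C=C1[C@H]2C[C@H]3[C@@H](C(C)C)[C@H](OC(=O)C[C@](C)(O)C[C@@H](C)CC)C[C@]3(C)C[C@@H]2/C(C)=C\C[C@H]2[C@H](C)OC(=O)C(=O)[C@@]12O | intermediate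
45 | CNP0331120.1 | C=C1[C@H]2C[C@H]3[C@@H](C(C)C)[C@H](OC(=O)C[C@](C)(O)C[C@@H](C)CC)C[C@]3(C)C[C@@H]2/C(C)=C\C[C@H]2[C@H](C)OC(=O)[C@@H](O)[C@@]12O | target

## Step count and risks

Total steps: 28. Longest linear sequence: 18 (steps 3–14, 18–21, 27, 28).

Steps most likely to fail:

Step 6 (Pauson–Khand reaction of a 1,7-enyne with a branched internal alkyne and a 1,1-disubstituted alkene). The fallback sets out from 11. Ni(cod)2 (1.1 equiv), P(n-Bu)3 and 2,6-dimethylphenyl isocyanide in DMF at 100 °C effect a zerovalent-nickel enyne–isocyanide [2+2+1] cyclisation that replaces CO by the isocyanide. This gives ethyl (5S,6S,7aS)-5-{[(S)-4-benzyl-2-oxo-1,3-oxazolidin-3-yl]carbonyl}-2-[(2,6-dimethylphenyl)imino]-7a-methyl-3-(propan-2-yl)-2,4,5,6,7,7a-hexahydro-1H-indene-6-carboxylate F1. Hydrolysis of the imine with aqueous oxalic acid in THF returns to the route at 12.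

Step 19 (ring-closing metathesis; the exocyclic methylene with the allyl group could close a cyclopentene instead, and the alkyne could enter enyne metathesis). The fallback masks the exocyclic methylene before ring closure and sets out from 31. Quenching with aqueous NH4Cl instead of silylation gives the free 1,3-diol corresponding to 31 F2. VO(acac)2 (5 mol %) and t-BuOOH in CH2Cl2 at 0 °C, directed by the tertiary allylic hydroxyl, epoxidise only the exocyclic methylene and give the spiro-epoxide of that diol F3 (either epoxide epimer). t-Bu2Si(OTf)2 and 2,6-lutidine give the di-tert-butylsilylene acetal of the epoxy diol F4. The second-generation Grubbs catalyst (toluene, 80 °C) then has only the isopropenyl/allyl pair to close and gives the ring C closed spiro-epoxide F5. Stereospecific deoxygenation with WCl6/n-BuLi (THF, −78 → 23 °C) returns to the route at 33.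

Step 21 (the proposed new oxidative lactonisation). The fallback uses known chemistry and sets out from 34. CpRu(cod)Cl (cat.), tri(2-furyl)phosphine, N-hydroxysuccinimide, Bu4NPF6 and NaHCO3 in DMF/H2O at 90 °C effect the Trost cycloisomerisation–oxidation of the bis-homopropargylic alcohol through a ruthenium vinylidene. This gives the δ-lactone with CH2 at the α-carbon F6. t-BuMe2SiOTf (1.05 equiv) and 2,6-lutidine at −78 °C give its ring A tert-butyldimethylsilyl ether F7. LiN(i-Pr)2 (2.2 equiv) followed by 2-(phenylsulfonyl)-3-phenyloxaziridine gives the α-hydroxy lactone with the new hydroxyl cis to the tertiary hydroxyl F8. Dess–Martin periodinane gives the silyl-protected α-keto lactone F9. HF·pyridine in THF removes the silyl ether and returns to the route at 35.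

Further compounds

F1 | step 6 | ethyl (5S,6S,7aS)-5-{[(S)-4-benzyl-2-oxo-1,3-oxazolidin-3-yl]carbonyl}-2-[(2,6-dimethylphenyl)imino]-7a-methyl-3-(propan-2-yl)-2,4,5,6,7,7a-hexahydro-1H-indene-6-carboxylate | O=C(N1C(=O)OC[C@@H]1Cc1ccccc1)[C@H]2CC3=C(C(C)C)C(=Nc4c(C)cccc4C)C[C@]3(C)C[C@@H]2C(=O)OCC
F2 | step 19 | free 1,3-diol corresponding to 31 | C=C([C@H]1C[C@H]2[C@@H](C(C)C)[C@H](O[Si](C)(C)C(C)(C)C)C[C@]2(C)C[C@@H]1C(C)=C)[C@](O)(C#C[Si](C(C)C)(C(C)C)C(C)C)[C@@H](CC=C)[C@H](C)O
F3 | step 19 | spiro-epoxide of diol F2 at the exocyclic methylene (either epoxide epimer) | C1OC1([C@H]2C[C@H]3[C@@H](C(C)C)[C@H](O[Si](C)(C)C(C)(C)C)C[C@]3(C)C[C@@H]2C(C)=C)[C@](O)(C#C[Si](C(C)C)(C(C)C)C(C)C)[C@@H](CC=C)[C@H](C)O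
F4 | step 19 | di-tert-butylsilylene acetal of epoxy diol F3 | C1OC1([C@H]2C[C@H]3[C@@H](C(C)C)[C@H](O[Si](C)(C)C(C)(C)C)C[C@]3(C)C[C@@H]2C(C)=C)[C@](O4)(C#C[Si](C(C)C)(C(C)C)C(C)C)[C@@H](CC=C)[C@H](C)O[Si]4(C(C)(C)C)C(C)(C)C
F5 | step 19 | ring C closed analogue of 33 with the exocyclic methylene as a spiro-oxirane | C1OC12[C@H]3C[C@H]4[C@@H](C(C)C)[C@H](O[Si](C)(C)C(C)(C)C)C[C@]4(C)C[C@@H]3/C(C)=C\C[C@H]3[C@H](C)O[Si](C(C)(C)C)(C(C)(C)C)O[C@]23C#C[Si](C(C)C)(C(C)C)C(C)C
F6 | step 21 | δ-lactone corresponding to 35 with CH2 in place of the ketone | C=C1[C@H]2C[C@H]3[C@@H](C(C)C)[C@H](O)C[C@]3(C)C[C@@H]2/C(C)=C\C[C@H]2[C@H](C)OC(=O)C[C@@]12O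
F7 | step 21 | ring A tert-butyldimethylsilyl ether of lactone F6 | C=C1[C@H]2C[C@H]3[C@@H](C(C)C)[C@H](O[Si](C)(C)C(C)(C)C)C[C@]3(C)C[C@@H]2/C(C)=C\C[C@H]2[C@H](C)OC(=O)C[C@@]12O
F8 | step 21 | α-hydroxy lactone from F7 with the secondary hydroxyl cis to the tertiary hydroxyl | C=C1[C@H]2C[C@H]3[C@@H](C(C)C)[C@H](O[Si](C)(C)C(C)(C)C)C[C@]3(C)C[C@@H]2/C(C)=C\C[C@H]2[C@H](C)OC(=O)[C@H](O)[C@@]12O
F9 | step 21 | ring A tert-butyldimethylsilyl ether of α-keto lactone 35 | C=C1[C@H]2C[C@H]3[C@@H](C(C)C)[C@H](O[Si](C)(C)C(C)(C)C)C[C@]3(C)C[C@@H]2/C(C)=C\C[C@H]2[C@H](C)OC(=O)C(=O)[C@@]12O
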